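**Retrosynthetic overview**

1. Numbering runs C1 (alkyne CH) to C15 (ethyl CH3). The target is a 2,8-dioxabicyclo[5.2.1]decane: an oxolane ring (O, C6, C7, C8, C9) whose C7 and C9 are bridged by O–C13–C12–C11–C10 (the oxocane ring).
2. The side chain comes last: the (Z)-enyne C1–C4 by Peterson olefination of a C4 aldehyde; C4–C5 and the C6 stereocentre by allyl addition to a C6 lactone carbonyl and hemiketal reduction.
3. Key disconnection: the oxocane ring is cut at O–C7 and at C10–C11, giving a C6–C10 α-diazo lactone with a CHBr2 group at C10 and (R)-pent-1-en-3-ol (C11–C15).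
4. Enabling features: C7 is the α-carbon of the lactone C6(=O)–O of the five-membered ring (copper carbene, O–H insertion). C10(Br)–C11H2–C12(Br) is the retron of a Kharasch atom-transfer addition of a 1,1-dibromide across the terminal alkene C11=C12. The cis-1,3 arms at C7 and C9 template the ring closure.
5. Ring order: the five-membered ring is bought (glutamic-acid-derived lactone); the oxocane ring is closed in the key step, which also installs both C–Br bonds and three stereocentres (C7, C10, C12).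

Key step: step 4

Remark on the chemistry: both starting materials are assumed to be available as single enantiomers; the diazo lactone is used without storage.

**Step 1**
Reactants: 1 (5S)-5-(hydroxymethyl)oxolan-2-one
Product: 2 (2S)-5-oxooxolane-2-carbaldehyde
Conditions: TEMPO (10 mol %), PhI(OAc)2, CH2Cl2, 25 °C
Reagents that add atoms: none
Why: Oxoammonium (TEMPO) oxidation of the primary alcohol to the aldehyde under non-basic conditions, which should leave the adjacent C9 stereocentre untouched.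

**Step 2**
Reactants: 2 (2S)-5-oxooxolane-2-carbaldehyde
Product: 3 (5S)-5-(dibromomethyl)oxolan-2-one
Conditions: (PhO)3P, Br2, CH2Cl2, −78 °C; then 2, −78 → 25 °C
Reagents that add atoms: bromine, BrBr
Why: Deoxygenative gem-dibromination of an aldehyde with triphenyl phosphite dibromide (bromophosphonium activation of the carbonyl oxygen, then two bromide deliveries); no base is present, so C9 should not epimerise.

**Step 3**
Reactants: 3 (5S)-5-(dibromomethyl)oxolan-2-one
Product: 5 (5S)-3-diazo-5-(dibromomethyl)oxolan-2-one, via trifluoroacetyl lactone 4 (not isolated)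
Conditions: LiN(SiMe3)2, THF, −78 °C; CF3CO2CH2CF3; aq. HCl work-up; then MeSO2N3, Et3N, H2O (1 equiv), MeCN, 25 °C
Reagents that add atoms: methanesulfonyl azide, CS(=O)(=O)N=[N+]=[N-]
Why: Detrifluoroacetylative Regitz diazo transfer: the kinetic lactone enolate is C-acylated, the activated 1,3-dicarbonyl 4 accepts the diazo group from the sulfonyl azide and loses the trifluoroacetyl group, and C9 is not touched.

**Step 4**
Reactants: 5 (5S)-3-diazo-5-(dibromomethyl)oxolan-2-one; 6 (3R)-pent-1-en-3-ol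
Product: 8 (1S,3R,4S,6S,7S)-4,6-dibromo-3-ethyl-2,8-dioxabicyclo[5.2.1]decan-9-one, via allylic ether 7 (not isolated)
Conditions: Cu(MeCN)4PF6 (5 mol %), tris(2-pyridylmethyl)amine (5 mol %), AIBN (10 mol %), ClCH2CH2Cl (0.01 M), 25 °C (5 added slowly), then 80 °C
Reagents that add atoms: none
Why: Proposed new method: monovalent copper turns diazo lactone 5 into a copper carbene that is trapped by the hydroxyl of 6 (oxonium ylide, then proton delivery to C7 anti to the dibromomethyl group) to give the 2,4-cis ether 7 with the new O–C7 bond, and on heating the same complex abstracts one bromine atom from the CHBr2 group so that the α-bromoalkyl radical at C10 adds to the terminal alkene carbon C11 and the resulting C12 radical takes a bromine atom back from the divalent copper bromide complex. The closest known reaction types are the copper-catalysed O–H insertion of α-diazo esters and lactones and the copper-catalysed Kharasch addition and atom-transfer radical cyclisation of polyhaloalkanes such as CHBr3 and CBr4; new are their union in one flask and a non-activated 1,1-dibromoalkane as radical source, which is reasoned to work because the geminal bromine weakens the C–Br bond and the reversible capping of radicals by copper tolerates a slow ring closure. The oxocane ring, and with it the 2,8-dioxabicyclo[5.2.1]decane, is closed in the 8-endo-trig radical mode. C7 is set by protonation anti to the C9 substituent (the cis epimer is also the more stable one and the only one whose arms can meet), C10 by the transition state that keeps the C–Br bond anti to the C9–O bond and outside the forming bicycle, and C12 by bromine-atom transfer to the ring radical anti to the neighbouring ethyl group, while C9 and C13 come from 5 and 6. The step needs 8-endo over 7-exo closure and cyclisation over intermolecular addition, which should be secured by attack at the unsubstituted alkene terminus (secondary radical), the cis-1,3 placement of both arms on the five-membered lactone and high dilution.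

**Step 5**
Reactants: 8 (1S,3R,4S,6S,7S)-4,6-dibromo-3-ethyl-2,8-dioxabicyclo[5.2.1]decan-9-one
Product: 9 (1S,3R,4S,6S,7S)-4,6-dibromo-3-ethyl-9-(prop-2-en-1-yl)-2,8-dioxabicyclo[5.2.1]decan-9-ol (either configuration at the hemiketal carbon)
Conditions: CH2=CHCH2MgBr (1.2 equiv), THF, −78 °C; H2O work-up
Reagents that add atoms: allylmagnesium bromide, C=CC[Mg]Br
Why: Grignard addition to the lactone carbonyl at low temperature should stop at the magnesium hemiketal, because enolisation towards the bridgehead C7 is disfavoured and secondary alkyl bromides are inert to the reagent at −78 °C; the hemiketal configuration is of no consequence.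

**Step 6**
Reactants: 9 (1S,3R,4S,6S,7S)-4,6-dibromo-3-ethyl-9-(prop-2-en-1-yl)-2,8-dioxabicyclo[5.2.1]decan-9-ol
Product: 10 (1S,3R,4S,6S,7S,9S)-4,6-dibromo-3-ethyl-9-(prop-2-en-1-yl)-2,8-dioxabicyclo[5.2.1]decane
Conditions: Et3SiH, BF3·OEt2, CH2Cl2, −78 → −20 °C
Reagents that add atoms: none
Why: Ionic hydrogenation of the cyclic oxocarbenium ion from the hemiketal; hydride is expected to enter at C6 from the convex face, opposite the C7 oxygen and the five-atom bridge, which places the allyl group cis to the bridge and sets C6.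

**Step 7**
Reactants: 10 (1S,3R,4S,6S,7S,9S)-4,6-dibromo-3-ethyl-9-(prop-2-en-1-yl)-2,8-dioxabicyclo[5.2.1]decane
Product: 12 2-[(1S,3R,4S,6S,7S,9S)-4,6-dibromo-3-ethyl-2,8-dioxabicyclo[5.2.1]decan-9-yl]acetaldehyde, via ozonide 11 (not isolated)
Conditions: O3, CH2Cl2, −78 °C; then PPh3, −78 → 25 °C
Reagents that add atoms: ozone, [O-][O+]=O
Why: Ozonolysis of the terminal alkene with reductive work-up gives the C4 aldehyde; ethers and alkyl bromides are inert to ozone at −78 °C.

**Step 8**
Reactants: 12 2-[(1S,3R,4S,6S,7S,9S)-4,6-dibromo-3-ethyl-2,8-dioxabicyclo[5.2.1]decan-9-yl]acetaldehyde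
Product: 13 [(3Z)-5-[(1S,3R,4S,6S,7S,9S)-4,6-dibromo-3-ethyl-2,8-dioxabicyclo[5.2.1]decan-9-yl]pent-3-en-1-yn-1-yl]tri(propan-2-yl)silane
Conditions: i-Pr3SiC≡CCH2Si(i-Pr)3, n-BuLi, THF, −78 °C; then 12, −78 → −20 °C
Reagents that add atoms: 1,3-bis(triisopropylsilyl)propyne, CC(C)[Si](C(C)C)(C(C)C)CC#C[Si](C(C)C)(C(C)C)C(C)C
Why: Peterson olefination with the lithiated bis-silyl propyne: carbonyl addition and spontaneous syn-elimination of silanolate should give the (Z)-enyne selectively, and the hindered reagent should spare the aldehyde α-protons and the secondary bromides at −78 °C.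

**Step 9**
Reactants: 13 [(3Z)-5-[(1S,3R,4S,6S,7S,9S)-4,6-dibromo-3-ethyl-2,8-dioxabicyclo[5.2.1]decan-9-yl]pent-3-en-1-yn-1-yl]tri(propan-2-yl)silane
Product: 14 (1S,3R,4S,6S,7S,9S)-4,6-dibromo-3-ethyl-9-[(2Z)-pent-2-en-4-yn-1-yl]-2,8-dioxabicyclo[5.2.1]decane
Conditions: n-Bu4NF, THF, 0 °C
Reagents that add atoms: none
Why: Fluoride-induced protodesilylation of the alkynylsilane; at 0 °C the secondary bromides, the (Z)-alkene and the ether rings should be untouched.

**Compound list**

1 | (5S)-5-(hydroxymethyl)oxolan-2-one | OC[C@@H]1CCC(=O)O1 | starting material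
2 | (2S)-5-oxooxolane-2-carbaldehyde | O=C[C@@H]1CCC(=O)O1 | intermediate
3 | (5S)-5-(dibromomethyl)oxolan-2-one | BrC(Br)[C@@H]1CCC(=O)O1 | intermediate
4 | (5S)-5-(dibromomethyl)-3-(2,2,2-trifluoroacetyl)oxolan-2-one (C3 epimers and enol) | BrC(Br)[C@@H]1CC(C(=O)C(F)(F)F)C(=O)O1 | intermediate
5 | (5S)-3-diazo-5-(dibromomethyl)oxolan-2-one | BrC(Br)[C@@H]1CC(=[N+]=[N-])C(=O)O1 | intermediate
6 | (3R)-pent-1-en-3-ol | CC[C@@H](O)C=C | starting material
7 | (3S,5S)-5-(dibromomethyl)-3-[(3R)-pent-1-en-3-yloxy]oxolan-2-one (2,4-cis lactone) | O=C1O[C@H](C(Br)Br)C[C@@H]1O[C@H](CC)C=C | intermediate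
8 | (1S,3R,4S,6S,7S)-4,6-dibromo-3-ethyl-2,8-dioxabicyclo[5.2.1]decan-9-one | O=C1O[C@H]2C[C@@H]1O[C@H](CC)[C@@H](Br)C[C@@H]2Br | intermediate
9 | (1S,3R,4S,6S,7S)-4,6-dibromo-3-ethyl-9-(prop-2-en-1-yl)-2,8-dioxabicyclo[5.2.1]decan-9-ol (hemiketal, either configuration at C9 of the bicycle) | C=CCC1(O)O[C@H]2C[C@@H]1O[C@H](CC)[C@@H](Br)C[C@@H]2Br | intermediate
10 | (1S,3R,4S,6S,7S,9S)-4,6-dibromo-3-ethyl-9-(prop-2-en-1-yl)-2,8-dioxabicyclo[5.2.1]decane | C=CC[C@@H]1O[C@H]2C[C@@H]1O[C@H](CC)[C@@H](Br)C[C@@H]2Br | intermediate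
11 | 3-{[(1S,3R,4S,6S,7S,9S)-4,6-dibromo-3-ethyl-2,8-dioxabicyclo[5.2.1]decan-9-yl]methyl}-1,2,4-trioxolane (ozonide) | C1OOC(C[C@@H]2O[C@H]3C[C@@H]2O[C@H](CC)[C@@H](Br)C[C@@H]3Br)O1 | intermediate
12 | 2-[(1S,3R,4S,6S,7S,9S)-4,6-dibromo-3-ethyl-2,8-dioxabicyclo[5.2.1]decan-9-yl]acetaldehyde | O=CC[C@@H]1O[C@H]2C[C@@H]1O[C@H](CC)[C@@H](Br)C[C@@H]2Br | intermediate
13 | [(3Z)-5-[(1S,3R,4S,6S,7S,9S)-4,6-dibromo-3-ethyl-2,8-dioxabicyclo[5.2.1]decan-9-yl]pent-3-en-1-yn-1-yl]tri(propan-2-yl)silane | CC(C)[Si](C(C)C)(C(C)C)C#C/C=C\C[C@@H]1O[C@H]2C[C@@H]1O[C@H](CC)[C@@H](Br)C[C@@H]2Br | intermediate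
14 | (1S,3R,4S,6S,7S,9S)-4,6-dibromo-3-ethyl-9-[(2Z)-pent-2-en-4-yn-1-yl]-2,8-dioxabicyclo[5.2.1]decane | C#C/C=C\C[C@@H]1O[C@H]2C[C@@H]1O[C@H](CC)[C@@H](Br)C[C@@H]2Br | target

Total step count: 9. Longest linear sequence: 9 steps (1 to 14); 6 enters at step 4.

**Steps most likely to fail**

Step 4 (proposed new method). What may go wrong: bromine-atom abstraction from the non-activated 1,1-dibromide may be too slow; 7-exo or intermolecular radical addition may compete; bromine may be delivered with the wrong facial sense at C10 or C12; the carbene may cyclopropanate the alkene instead of inserting into O–H; the trans epimer of the ether at C7 may accumulate without cyclising. Fallback with known chemistry, setting out from 2 and 6 and returning to the route at 8: the C10–C11 bond is made first by a polar aldol reaction and the O–C7 bond last by a ring-closing carbene O–H insertion.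
- Silylation of 6 (t-BuMe2SiCl, imidazole) should give tert-butyl(dimethyl)[(3R)-pent-1-en-3-yloxy]silane F1.
- Wacker oxidation (PdCl2, CuCl, O2, DMF/H2O) should give (3R)-3-{[tert-butyl(dimethyl)silyl]oxy}pentan-2-one F2.
- Kinetic enolisation (LiN(i-Pr)2, Me3SiCl, −78 °C) should give (3R)-3-{[tert-butyl(dimethyl)silyl]oxy}-2-[(trimethylsilyl)oxy]pent-1-ene F3.
- Mukaiyama aldol addition of F3 to aldehyde 2 (BF3·OEt2, −78 °C, Felkin–Anh control by the C9 oxygen) should give (5S)-5-[(1R,4R)-4-{[tert-butyl(dimethyl)silyl]oxy}-1-hydroxy-3-oxohexyl]oxolan-2-one F4.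
- Evans–Saksena reduction (Me4NBH(OAc)3, MeCN/AcOH) should give the 1,3-anti diol (5S)-5-[(1R,3R,4R)-4-{[tert-butyl(dimethyl)silyl]oxy}-1,3-dihydroxyhexyl]oxolan-2-one F5.
- Appel-type double displacement with inversion (CBr4, P(n-C8H17)3, toluene, 70 °C) should give (5S)-5-[(1S,3S,4R)-1,3-dibromo-4-{[tert-butyl(dimethyl)silyl]oxy}hexyl]oxolan-2-one F6.
- Detrifluoroacetylative diazo transfer as in step 3 should pass through (5S)-5-[(1S,3S,4R)-1,3-dibromo-4-{[tert-butyl(dimethyl)silyl]oxy}hexyl]-3-(2,2,2-trifluoroacetyl)oxolan-2-one F7 to (5S)-3-diazo-5-[(1S,3S,4R)-1,3-dibromo-4-{[tert-butyl(dimethyl)silyl]oxy}hexyl]oxolan-2-one F8.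
- Buffered desilylation (n-Bu4NF, AcOH, THF, 0 °C) should give (5S)-3-diazo-5-[(1S,3S,4R)-1,3-dibromo-4-hydroxyhexyl]oxolan-2-one F9.
- Rh2(OAc)4 (divalent rhodium) in CH2Cl2 at high dilution should close the eight-membered ring by intramolecular carbene O–H insertion, for which only the cis-bridged mode is possible, to give 8.

Step 6. What may go wrong: poor or reversed facial selectivity of hydride delivery to the oxocarbenium ion, giving the C6 epimer with the allyl group trans to the bridge. Fallback, setting out from 8 and returning at 10: the order of introduction is reversed, so that the carbon nucleophile enters on the face that hydride prefers.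
- Reduction with i-Bu2AlH (CH2Cl2, −78 °C) should give the lactol (1S,3R,4S,6S,7S)-4,6-dibromo-3-ethyl-2,8-dioxabicyclo[5.2.1]decan-9-ol F10.
- Acetylation (Ac2O, pyridine) should give (1S,3R,4S,6S,7S)-4,6-dibromo-3-ethyl-2,8-dioxabicyclo[5.2.1]decan-9-yl acetate F11.
- BF3·OEt2-promoted substitution with allyltrimethylsilane (CH2Cl2, −78 °C) should return to 10.

Step 8. What may go wrong: poor Z/E selectivity of the olefination, or base-induced loss of HBr from the secondary bromides and enolisation of the β-alkoxy aldehyde by the lithium reagent. Fallback, setting out from 12 and returning at 13: the enyne is built in two stages.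
- Stork–Zhao olefination (Ph3P(CH2I)I, NaN(SiMe3)2, THF/DMPU, −78 °C) should give (1S,3R,4S,6S,7S,9S)-4,6-dibromo-3-ethyl-9-[(2Z)-3-iodoprop-2-en-1-yl]-2,8-dioxabicyclo[5.2.1]decane F12.
- Sonogashira coupling with (triisopropylsilyl)acetylene (Pd(PPh3)4 as zerovalent palladium, CuI, i-Pr2NH, 25 °C) should return to 13; unactivated secondary alkyl bromides do not undergo oxidative addition under these conditions.

**Further compounds**

F1 | step 4 | tert-butyl(dimethyl)[(3R)-pent-1-en-3-yloxy]silane | CC[C@@H](O[Si](C)(C)C(C)(C)C)C=C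
F2 | step 4 | (3R)-3-{[tert-butyl(dimethyl)silyl]oxy}pentan-2-one | CC[C@@H](O[Si](C)(C)C(C)(C)C)C(C)=O
F3 | step 4 | (3R)-3-{[tert-butyl(dimethyl)silyl]oxy}-2-[(trimethylsilyl)oxy]pent-1-ene | CC[C@@H](O[Si](C)(C)C(C)(C)C)C(=C)O[Si](C)(C)C
F4 | step 4 | (5S)-5-[(1R,4R)-4-{[tert-butyl(dimethyl)silyl]oxy}-1-hydroxy-3-oxohexyl]oxolan-2-one | CC[C@@H](O[Si](C)(C)C(C)(C)C)C(=O)C[C@@H](O)[C@@H]1CCC(=O)O1
F5 | step 4 | (5S)-5-[(1R,3R,4R)-4-{[tert-butyl(dimethyl)silyl]oxy}-1,3-dihydroxyhexyl]oxolan-2-one | CC[C@@H](O[Si](C)(C)C(C)(C)C)[C@H](O)C[C@@H](O)[C@@H]1CCC(=O)O1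
F6 | step 4 | (5S)-5-[(1S,3S,4R)-1,3-dibromo-4-{[tert-butyl(dimethyl)silyl]oxy}hexyl]oxolan-2-one | CC[C@@H](O[Si](C)(C)C(C)(C)C)[C@@H](Br)C[C@H](Br)[C@@H]1CCC(=O)O1
F7 | step 4 | (5S)-5-[(1S,3S,4R)-1,3-dibromo-4-{[tert-butyl(dimethyl)silyl]oxy}hexyl]-3-(2,2,2-trifluoroacetyl)oxolan-2-one | CC[C@@H](O[Si](C)(C)C(C)(C)C)[C@@H](Br)C[C@H](Br)[C@@H]1CC(C(=O)C(F)(F)F)C(=O)O1
F8 | step 4 | (5S)-3-diazo-5-[(1S,3S,4R)-1,3-dibromo-4-{[tert-butyl(dimethyl)silyl]oxy}hexyl]oxolan-2-one | CC[C@@H](O[Si](C)(C)C(C)(C)C)[C@@H](Br)C[C@H](Br)[C@@H]1CC(=[N+]=[N-])C(=O)O1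
F9 | step 4 | (5S)-3-diazo-5-[(1S,3S,4R)-1,3-dibromo-4-hydroxyhexyl]oxolan-2-one | CC[C@@H](O)[C@@H](Br)C[C@H](Br)[C@@H]1CC(=[N+]=[N-])C(=O)O1
F10 | step 6 | (1S,3R,4S,6S,7S)-4,6-dibromo-3-ethyl-2,8-dioxabicyclo[5.2.1]decan-9-ol | OC1O[C@H]2C[C@@H]1O[C@H](CC)[C@@H](Br)C[C@@H]2Br
F11 | step 6 | (1S,3R,4S,6S,7S)-4,6-dibromo-3-ethyl-2,8-dioxabicyclo[5.2.1]decan-9-yl acetate | CC(=O)OC1O[C@H]2C[C@@H]1O[C@H](CC)[C@@H](Br)C[C@@H]2Br
F12 | step 8 | (1S,3R,4S,6S,7S,9S)-4,6-dibromo-3-ethyl-9-[(2Z)-3-iodoprop-2-en-1-yl]-2,8-dioxabicyclo[5.2.1]decane | I/C=C\C[C@@H]1O[C@H]2C[C@@H]1O[C@H](CC)[C@@H](Br)C[C@@H]2Br
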